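## Analysis of the target

The target is a 5,6,7,8-tetrahydro-1H-isochromen-8-one: a 2H-pyran (O2, C1, C3, C4, C4a, C8a) fused through C4a–C8a to a cyclohexenone (C4a, C5, C6, C7, C8, C8a), so that O2–C3=C4–C4a=C8a–C8=O is one doubly vinylogous ester. C1 is a CH2 group, C3 carries a trans-3-methyloxiran-2-yl group, C7 a methyl group and a tertiary hydroxyl, and C6 the ester of orsellinic acid. There are four stereocentres. C6 (R) and C7 (R) are neighbours with their oxygens cis on the carbocycle. The two oxirane carbons (2S,3R, trans) lie beyond the flat dienyl ether, out of reach of the ring stereocentres, and need a reagent-controlled step. The sensitive groups are the alkenyl oxirane (acid, π-acids, zerovalent palladium), the vinylogous ester (amines, aqueous acid), the tertiary α-ketol (acyloin shift), the C6 oxygen β to the C8 ketone (retro-aldol) and the free resorcinol. The hard points are the fully substituted C4a=C8a bond with two different carbon arms, the regiochemistry of pyran closure, and the late, acid-free introduction of the oxirane and of a di-ortho-substituted benzoate. The strategy rests on one feature: the ring-fusion carbons C4a and C8a are the β- and α-carbons of the C8 enone, and each carries exactly one pyran carbon (C4 and C1), so both arms can be delivered to a cyclohexenone in one conjugate addition with enolate capture.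

## Retrosynthetic reasoning

Ester C6–O. The orsellinate is cut first, giving diol 24 and the acyl chloride 28 (from acid 27, from orsellinic acid 25); 29 is the silyl-protected ester. The ester would not survive organoaluminium reagents or a lithium amide, and in 24 the secondary C6 hydroxyl is the only acylable one. The phenols travel as silyl ethers so that the last step is a buffered fluoride treatment.

Pyran bond O2–C3. Diol 24 is an isomer of the hydroxy enynone 23, in which the C1 hydroxyl and the C3≡C4 alkyne sit cis on C4a=C8a. Cutting here removes the heterocycle and leaves a plain carbocycle. The forward step must put oxygen on C3 (6-endo) and not on C4 (5-exo, furan). An alkoxide cannot reach the conjugated π-system of the alkyne in plane, so the closure is planned with a nucleophilic amine catalyst that first makes C3 trigonal.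

C4a=C8a double bond. Triol 23 comes from its tris-silyl ether 22, and 22 from the saturated ketone 18 by dehydrogenation through enolate 19, selenide 20 and selenoxide 21. C7 is quaternary, so C8a is the only enolisable position and no regiochemical choice exists.

Oxirane. 18 comes from the (E)-propenyl compound 17 by asymmetric epoxidation. At this stage the propenyl group is the only alkene, and the oxirane is introduced only after all organoaluminium chemistry.

Key disconnection C4–C4a and C1–C8a. 17 is the silyl ether of aldol 16. Cutting both bonds gives enone 8, the enynyl alane 14 and formaldehyde 12. All carbons of the bicyclic core are then in place, and the two new stereocentres are erased later, so only constitution has to be controlled.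

Enyne fragment. Alane 14 comes from the lithium enynide 13, which is set free from the distillable C-silyl enyne 11 by cleavage of its C–Si bond. 11 is cut at the bond between alkyne and alkene into (E)-1-bromoprop-1-ene 9 and ethynyltrimethylsilane 10; the forward palladium/copper-catalysed coupling keeps the alkene geometry of 9. The silyl group raises the boiling point enough for distillation and masks the alkyne terminus that later carries aluminium.

Enone 8. The C4a=C8a alkene of 8 is opened by retro-metathesis to dienone 7. The vinyl group on C8 is cut to Weinreb amide 5. The C5–C4a bond is cut to the primary triflate 4 of hydroxy amide 3 and a copper-bound vinyl group. 3 is the aminolysis product of the bis-silyl lactone 2, made from 2-C-methyl-D-erythrono-1,4-lactone 1, which supplies C6 and C7 with both configurations. Triethylsilyl ethers are chosen because the tertiary C7 ether must later come off next to an oxirane.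

## Alternatives that were turned down

Alternative 1: Palladium-mediated carbocycle closure followed by oxa-electrocyclisation. The bis-silyl ether A1 of the bicyclic diol is cut at C4a–C8a and at O2–C1, which leads to the open-chain iodo dienedione A2: a (Z)-β-iodo enone (C3, C4, C4a) tethered through C5–C7 to a vinyl ketone (C8, C8a, C1). In the forward step (Pd(OAc)2, PPh3, Ag2CO3) zerovalent palladium inserts into C4a–I, the vinylpalladium adds 6-exo to C8a, β-hydride elimination leaves an exocyclic C8a=C1 methylene, and the 1-oxatriene closes by oxa-6π to the pyran.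
- For: two rings form in one operation, the pyran regiochemistry is fixed by a pericyclic step, no dehydrogenation is needed, and A1 is three steps from the target. On these points it is stronger than the chosen route, whose pyran closure is its least precedented step.
- Against: A2 combines a polymerisable vinyl ketone, a β-iodo enone open to addition–elimination and an α,β-epoxy ketone. The Z-iodoalkene cannot be made by hydroiodination once the oxirane is present. Carbopalladation must bond to the substituted α-carbon of the vinyl ketone against its electronic bias (7-endo competes). Zerovalent palladium ionises alkenyl oxiranes, and A1 contains one.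
- In its place the chosen route offers simple fragments, keeps the oxirane out of every organometallic step, and spreads the risk over steps that can be replaced singly.

Alternative 2: α-Ketol ring expansion. Enynone A3 is cut at C6–C7 and C6 is reattached to C8, giving the 1-acetylcyclopent-2-en-1-ol A4. In the forward step Al(O-t-Bu)3 chelates both oxygens and C6 shifts from the carbinol carbon to the acetyl carbon, which enlarges the ring and creates the C7 carbinol.
- For: the tetrasubstituted C4a=C8a enone arrives complete, so the dehydrogenation of the chosen route (step 10) is avoided; the shift is driven by ring enlargement and conjugation. On the dehydrogenation point it is stronger.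
- Against: A3 has the constitution of compound 22 apart from protecting groups, so the pyran closure remains unsolved. A4 needs its own asymmetric synthesis, including a quaternary carbinol at C8 that is set only to be destroyed. The vinylic C8a can migrate instead of the oxygenated sp3 carbon C6. The reversible shift can scramble C7 relative to C6. A Lewis acid with heat meets an alkynyl oxirane.
- In its place the chosen route takes C6 and C7 unchanged from the chiral pool and reaches the same type of intermediate in fewer operations.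

Alternative 3: Vinylogous aldol annulation onto a preformed pyran. The C7 silyl ether A5 of the bicyclic diol is cut at C5–C6, giving the keto aldehyde A6, a 4-methyl-2H-pyran acylated at C8a. In the forward step MgBr2·OEt2 and i-Pr2NEt generate the extended dienolate from the C4a methyl group, which adds to the magnesium-bound aldehyde and closes the carbocycle.
- For: pyran and oxirane are finished before the carbocycle, neither pyran closure nor dehydrogenation is needed late, and A5 has only its C6 hydroxyl free for the esterification. On these points it is stronger.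
- Against: the C6 configuration must be created under control of a quaternary C7 whose methyl and silyloxy groups differ little, so the cis diol is not secured. A6 is a non-enolisable β-keto aldehyde prone to deformylation. The dienolate can react at its α- or γ-carbon. The fragile pyran–oxirane unit is carried through a C–C bond formation.
- In its place the chosen route fixes C6 and C7 from the start and exposes the fragile dienyl oxirane only in the last three steps.

Key step: step 7

Assumption: lactone 1 and geometrically pure (E)-1-bromoprop-1-ene 9 are taken as purchasable, and the D-fructose-derived Shi ketone is taken to show its usual facial preference on the trans-enyne of 17.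

## Route

Step 1
Reactants: 1 2-C-methyl-D-erythrono-1,4-lactone
Product: 2 (3R,4R)-3-methyl-3,4-bis(triethylsilyloxy)oxolan-2-one
Conditions: Et3SiOTf, 2,6-lutidine, CH2Cl2, −78 → 0 °C
Reagents that add atoms: triethylsilyl trifluoromethanesulfonate, CC[Si](CC)(CC)OS(=O)(=O)C(F)(F)F
Why: Silyl triflate silylation of the secondary and the tertiary hydroxyl; no stereocentre is touched, and triethylsilyl ethers can later be removed from the tertiary C7 oxygen by buffered fluoride.

Step 2
Reactants: 2 (3R,4R)-3-methyl-3,4-bis(triethylsilyloxy)oxolan-2-one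
Product: 3 (2R,3R)-4-hydroxy-N-methoxy-N,2-dimethyl-2,3-bis(triethylsilyloxy)butanamide
Conditions: MeNH(OMe)·HCl, AlMe3, CH2Cl2, 0 °C → rt; aq. KNaC4H4O6
Reagents that add atoms: N,O-dimethylhydroxylamine hydrochloride, CNOC.Cl
Why: Weinreb aminolysis of a lactone by the aluminium amide formed in the flask; it frees the C5 hydroxyl and installs the acyl donor for the vinyl ketone, and 3 should be used at once because γ-hydroxy amides relactonise.

Step 3
Reactants: 3 (2R,3R)-4-hydroxy-N-methoxy-N,2-dimethyl-2,3-bis(triethylsilyloxy)butanamide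
Product: 5 (2R,3R)-N-methoxy-N,2-dimethyl-2,3-bis(triethylsilyloxy)hex-5-enamide, via primary triflate 4 (not isolated)
Conditions: Tf2O, 2,6-lutidine, CH2Cl2, −78 °C; then (CH2=CH)2CuMgBr (from CH2=CHMgBr and CuI), THF, −78 → −30 °C; aq. NH4Cl
Reagents that add atoms: vinylmagnesium bromide, C=C[Mg]Br
Why: Copper-mediated sp3–sp2 coupling of a primary triflate; the triflate is made and consumed at −78 °C before the amide oxygen can displace it, a cuprate does not attack the Weinreb amide, and C6 is not involved, so its configuration is kept.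

Step 4
Reactants: 5 (2R,3R)-N-methoxy-N,2-dimethyl-2,3-bis(triethylsilyloxy)hex-5-enamide
Product: 7 (4R,5R)-4-methyl-4,5-bis(triethylsilyloxy)octa-1,7-dien-3-one, via magnesium hemiaminal alkoxide 6 (not isolated)
Conditions: CH2=CHMgBr, THF, 0 °C → rt; inverse quench into cold 1 M HCl
Reagents that add atoms: vinylmagnesium bromide, C=C[Mg]Br
Why: Weinreb ketone synthesis; the N,O-chelated adduct 6 prevents over-addition and collapses only on the acidic quench, which also protonates the released amine before it can add to the vinyl ketone.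

Step 5
Reactants: 7 (4R,5R)-4-methyl-4,5-bis(triethylsilyloxy)octa-1,7-dien-3-one
Product: 8 (5R,6R)-6-methyl-5,6-bis(triethylsilyloxy)cyclohex-2-en-1-one
Conditions: (H2IMes)(PCy3)Cl2Ru=CHPh (second-generation Grubbs catalyst, 5 mol%), CH2Cl2 (0.01 M), 40 °C
Reagents that add atoms: none
Why: Ring-closing olefin metathesis of a vinyl ketone with a terminal alkene, driven by loss of ethene; the carbene should load on the allyl terminus and close the six-membered enone.

Step 6
Reactants: 9 (E)-1-bromoprop-1-ene; 10 ethynyltrimethylsilane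
Product: 11 trimethyl[(3E)-pent-3-en-1-yn-1-yl]silane
Conditions: PdCl2(PPh3)2 (2 mol%), CuI (4 mol%), i-Pr2NH, THF, 0 °C → rt (closed vessel)
Reagents that add atoms: none
Why: Sonogashira coupling of an alkenyl bromide with a terminal alkyne; oxidative addition and reductive elimination at palladium retain the (E)-geometry, the silyl group blocks the second alkyne terminus, and the silyl enyne can be distilled, which gives a salt-free, halide-free precursor of the alane.

Step 7
Reactants: 11 trimethyl[(3E)-pent-3-en-1-yn-1-yl]silane; 8 (5R,6R)-6-methyl-5,6-bis(triethylsilyloxy)cyclohex-2-en-1-one; 12 formaldehyde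
Product: 16 (2R,3R,5R,6R)-2-(hydroxymethyl)-6-methyl-3-[(3E)-pent-3-en-1-yn-1-yl]-5,6-bis(triethylsilyloxy)cyclohexan-1-one, via lithium enynide 13 (not isolated), via dimethyl(enynyl)alane 14 (not isolated), via dimethylaluminium enolate 15 (not isolated)
Conditions: 11, MeLi, THF, 0 °C → rt; solvent exchange to Et2O; Me2AlCl, 0 °C; Ni(acac)2 (10 mol%), i-Bu2AlH (10 mol%), then 8, Et2O, −5 °C; CH2O (gas), −40 → 0 °C; aq. KNaC4H4O6
Reagents that add atoms: none
Why: i-Bu2AlH reduces Ni(acac)2 to a low-valent nickel species, which transfers an electron to the alane-bound enone; the nickel oxa-allyl intermediate takes the alkynyl group from aluminium and reductive elimination forms C4–C4a at the β-carbon, leaving the dimethylaluminium enolate 15. This enolate can only be the C8=C8a isomer because C7 bears no hydrogen, and it adds to monomeric formaldehyde through a closed six-membered aluminium transition state to form C1–C8a. The closest known reaction type is the nickel-catalysed conjugate addition of dialkylaluminium acetylides to s-trans cyclic enones with aldehyde capture of the aluminium enolate. No ring is closed. The new centre C3 of the cyclohexanone (C4a) is controlled by the C5 silyloxy group (C6 of the target), the alkynyl group entering axially on the half-chair anti to it; the new centre C2 (C8a) is controlled by the C3 substituent, formaldehyde adding anti to it; both centres are erased in step 10, so only constitution counts. The step needs 1,4- over 1,2-addition, secured by the nickel catalyst (without it alkynylalanes do not add in conjugate fashion to enones locked s-trans); a single enolate regioisomer, secured by the quaternary C7; and a single hydroxymethylation, secured by the stable aluminium aldolate. The propenyl alkene and the silyl ethers are spectators, whereas an oxirane would be opened by the alane, which is why it is introduced afterwards.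

Step 8
Reactants: 16 (2R,3R,5R,6R)-2-(hydroxymethyl)-6-methyl-3-[(3E)-pent-3-en-1-yn-1-yl]-5,6-bis(triethylsilyloxy)cyclohexan-1-one
Product: 17 (2R,3R,5R,6R)-6-methyl-3-[(3E)-pent-3-en-1-yn-1-yl]-5,6-bis(triethylsilyloxy)-2-[(triethylsilyloxy)methyl]cyclohexan-1-one
Conditions: Et3SiCl, imidazole, CH2Cl2, 0 °C
Reagents that add atoms: chlorotriethylsilane, CC[Si](CC)(CC)Cl
Why: Silylation of the primary alcohol; it blocks dehydration and retro-aldol loss of formaldehyde from the β-hydroxy ketone in the basic steps that follow.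

Step 9
Reactants: 17 (2R,3R,5R,6R)-6-methyl-3-[(3E)-pent-3-en-1-yn-1-yl]-5,6-bis(triethylsilyloxy)-2-[(triethylsilyloxy)methyl]cyclohexan-1-one
Product: 18 (2R,3R,5R,6R)-6-methyl-3-{[(2R,3R)-3-methyloxiran-2-yl]ethynyl}-5,6-bis(triethylsilyloxy)-2-[(triethylsilyloxy)methyl]cyclohexan-1-one
Conditions: 1,2:4,5-di-O-isopropylidene-β-D-erythro-2,3-hexodiulo-2,6-pyranose (Shi ketone, 0.3 equiv), Oxone (2KHSO5·KHSO4·K2SO4), K2CO3, Bu4NHSO4, MeCN–CH2(OMe)2–aq. Na2B4O7 buffer, 0 °C
Reagents that add atoms: potassium peroxymonosulfate (active salt of Oxone), [K+].[O-]S(=O)(=O)OO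
Why: Shi asymmetric epoxidation of a trans-enyne by the chiral dioxirane; the spiro transition state should deliver oxygen in the sense that gives the (2R,3R)-oxirane, as with trans-β-methylstyrene, under reagent control because the alkyne spacer removes the ring stereocentres from the alkene. The alkyne and the hindered ketone should not react.

Step 10
Reactants: 18 (2R,3R,5R,6R)-6-methyl-3-{[(2R,3R)-3-methyloxiran-2-yl]ethynyl}-5,6-bis(triethylsilyloxy)-2-[(triethylsilyloxy)methyl]cyclohexan-1-one
Product: 22 (5R,6R)-6-methyl-3-{[(2R,3R)-3-methyloxiran-2-yl]ethynyl}-5,6-bis(triethylsilyloxy)-2-[(triethylsilyloxy)methyl]cyclohex-2-en-1-one, via lithium enolate 19 (not isolated), via α-selanyl ketone 20 (not isolated), via selenoxide 21 (not isolated)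
Conditions: LiN(i-Pr)2, THF, −78 °C; PhSeCl, −78 °C; then 30% H2O2, pyridine, CH2Cl2, 0 °C → rt
Reagents that add atoms: none
Why: α-Selenenylation of the only possible enolate and selenoxide syn-elimination; the selanyl group is expected to enter anti to the C3 alkynyl group and thus syn to H-3, and selenoxides eliminate away from an oxygen-bearing carbon, so the double bond should form toward C3 and erase both new centres of step 7.

Step 11
Reactants: 22 (5R,6R)-6-methyl-3-{[(2R,3R)-3-methyloxiran-2-yl]ethynyl}-5,6-bis(triethylsilyloxy)-2-[(triethylsilyloxy)methyl]cyclohex-2-en-1-one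
Product: 23 (5R,6R)-5,6-dihydroxy-2-(hydroxymethyl)-6-methyl-3-{[(2R,3R)-3-methyloxiran-2-yl]ethynyl}cyclohex-2-en-1-one
Conditions: HF·pyridine, pyridine, THF, 0 °C → rt
Reagents that add atoms: none
Why: Fluoride cleavage of all three triethylsilyl ethers under buffered, non-basic conditions; no alkoxide is formed, so the C1 oxygen cannot attack the alkyne, and an alkynyl oxirane should tolerate pyridine-buffered HF.

Step 12
Reactants: 23 (5R,6R)-5,6-dihydroxy-2-(hydroxymethyl)-6-methyl-3-{[(2R,3R)-3-methyloxiran-2-yl]ethynyl}cyclohex-2-en-1-one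
Product: 24 (6R,7R)-6,7-dihydroxy-7-methyl-3-[(2S,3R)-3-methyloxiran-2-yl]-5,6,7,8-tetrahydro-1H-isochromen-8-one
Conditions: DABCO (20 mol%), MeCN, rt
Reagents that add atoms: none
Why: Proposed new method: DABCO should add to C3, the δ-carbon of the 2-en-4-ynone, through the conjugated π-system that the tethered oxygen cannot reach in plane; proton transfer from the C1 hydroxyl to C4 gives a vinylammonium dienone and the C1 alkoxide, which adds 6-endo-trig to the now trigonal C3 and expels DABCO to leave the vinylogous ester. The closest known reaction type is the tertiary-amine-catalysed conjugate addition of alcohols to ynones, including the DMAP-mediated 6-endo closure of o-hydroxyaryl ynones to chromones; a plain alkoxide base is avoided because (Z)-2-en-4-yn-1-ols then close 5-exo to furans.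

Step 13
Reactants: 25 orsellinic acid
Product: 27 2,4-bis(tert-butyldimethylsilyloxy)-6-methylbenzoic acid, via silyl ester 26 (not isolated)
Conditions: t-BuMe2SiCl, imidazole, DMF, rt; then AcOH–THF–H2O, rt
Reagents that add atoms: tert-butyldimethylsilyl chloride, CC(C)(C)[Si](C)(C)Cl
Why: Persilylation followed by selective hydrolysis of the labile silyl ester; aryl silyl ethers are chosen so that the last deprotection needs neither acid, hydrogen nor an amine.

Step 14
Reactants: 27 2,4-bis(tert-butyldimethylsilyloxy)-6-methylbenzoic acid; 24 (6R,7R)-6,7-dihydroxy-7-methyl-3-[(2S,3R)-3-methyloxiran-2-yl]-5,6,7,8-tetrahydro-1H-isochromen-8-one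
Product: 29 (6R,7R)-7-hydroxy-7-methyl-3-[(2S,3R)-3-methyloxiran-2-yl]-8-oxo-5,6,7,8-tetrahydro-1H-isochromen-6-yl 2,4-bis(tert-butyldimethylsilyloxy)-6-methylbenzoate, via acyl chloride 28 (not isolated)
Conditions: 27, 1-chloro-N,N,2-trimethylprop-1-en-1-amine, CH2Cl2, 0 °C → rt; then 24, DMAP, Et3N, CH2Cl2, 0 °C → rt
Reagents that add atoms: none
Why: Acyl chloride formation under neutral conditions (Ghosez reagent) and DMAP-mediated esterification; the secondary C6 hydroxyl should react while the hydrogen-bonded tertiary α-ketol hydroxyl does not, and the C6–O bond is not broken, so C6 keeps its configuration.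

Step 15
Reactants: 29 (6R,7R)-7-hydroxy-7-methyl-3-[(2S,3R)-3-methyloxiran-2-yl]-8-oxo-5,6,7,8-tetrahydro-1H-isochromen-6-yl 2,4-bis(tert-butyldimethylsilyloxy)-6-methylbenzoate
Product: 30 (6R,7R)-7-hydroxy-7-methyl-3-[(2S,3R)-3-methyloxiran-2-yl]-8-oxo-5,6,7,8-tetrahydro-1H-isochromen-6-yl 2,4-dihydroxy-6-methylbenzoate (CNP0323247.1)
Conditions: Bu4NF, AcOH, THF, 0 °C
Reagents that add atoms: none
Why: Fluoride cleavage of the two aryl silyl ethers; acetic acid protonates the phenoxides at once, so that neither acyl migration to the C7 oxygen nor opening of the oxirane should occur.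

## Compound list

1 | 2-C-methyl-D-erythrono-1,4-lactone, (3R,4R)-3,4-dihydroxy-3-methyloxolan-2-one | O[C@@H]1COC(=O)[C@]1(C)O | starting material
2 | (3R,4R)-3-methyl-3,4-bis(triethylsilyloxy)oxolan-2-one | CC[Si](CC)(CC)O[C@@H]1COC(=O)[C@]1(C)O[Si](CC)(CC)CC | intermediate
3 | (2R,3R)-4-hydroxy-N-methoxy-N,2-dimethyl-2,3-bis(triethylsilyloxy)butanamide | CC[Si](CC)(CC)O[C@H](CO)[C@@](C)(O[Si](CC)(CC)CC)C(=O)N(C)OC | intermediate
4 | (2R,3R)-4-[methoxy(methyl)amino]-3-methyl-4-oxo-2,3-bis(triethylsilyloxy)butyl trifluoromethanesulfonate (formed in the flask) | CC[Si](CC)(CC)O[C@H](COS(=O)(=O)C(F)(F)F)[C@@](C)(O[Si](CC)(CC)CC)C(=O)N(C)OC | intermediate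
5 | (2R,3R)-N-methoxy-N,2-dimethyl-2,3-bis(triethylsilyloxy)hex-5-enamide | CC[Si](CC)(CC)O[C@H](CC=C)[C@@](C)(O[Si](CC)(CC)CC)C(=O)N(C)OC | intermediate
6 | bromomagnesium alkoxide of the N,O-hemiaminal formed from 5 and the vinyl Grignard reagent, configuration at C4 and C5 as in 5 (formed in the flask) | CC[Si](CC)(CC)O[C@H](CC=C)[C@@](C)(O[Si](CC)(CC)CC)C(O[Mg]Br)(C=C)N(C)OC | intermediate
7 | (4R,5R)-4-methyl-4,5-bis(triethylsilyloxy)octa-1,7-dien-3-one | CC[Si](CC)(CC)O[C@H](CC=C)[C@@](C)(O[Si](CC)(CC)CC)C(=O)C=C | intermediate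
8 | (5R,6R)-6-methyl-5,6-bis(triethylsilyloxy)cyclohex-2-en-1-one | CC[Si](CC)(CC)O[C@@H]1CC=CC(=O)[C@]1(C)O[Si](CC)(CC)CC | intermediate
9 | (E)-1-bromoprop-1-ene | C/C=C/Br | starting material
10 | ethynyltrimethylsilane | C#C[Si](C)(C)C | starting material
11 | trimethyl[(3E)-pent-3-en-1-yn-1-yl]silane | C/C=C/C#C[Si](C)(C)C | intermediate
12 | formaldehyde | C=O | starting material
13 | lithium (3E)-pent-3-en-1-yn-1-ide (formed in the flask) | [Li]C#C/C=C/C | intermediate
14 | dimethyl[(3E)-pent-3-en-1-yn-1-yl]alane (formed in the flask) | C[Al](C)C#C/C=C/C | intermediate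
15 | dimethylaluminium enolate (C1–O–Al, C1=C2) of (3R,5R,6R)-6-methyl-3-[(3E)-pent-3-en-1-yn-1-yl]-5,6-bis(triethylsilyloxy)cyclohexan-1-one (formed in the flask) | CC[Si](CC)(CC)O[C@@H]1C[C@@H](C#C/C=C/C)C=C(O[Al](C)C)[C@]1(C)O[Si](CC)(CC)CC | intermediate
16 | (2R,3R,5R,6R)-2-(hydroxymethyl)-6-methyl-3-[(3E)-pent-3-en-1-yn-1-yl]-5,6-bis(triethylsilyloxy)cyclohexan-1-one | CC[Si](CC)(CC)O[C@@H]1C[C@@H](C#C/C=C/C)[C@H](CO)C(=O)[C@]1(C)O[Si](CC)(CC)CC | intermediate
17 | (2R,3R,5R,6R)-6-methyl-3-[(3E)-pent-3-en-1-yn-1-yl]-5,6-bis(triethylsilyloxy)-2-[(triethylsilyloxy)methyl]cyclohexan-1-one | CC[Si](CC)(CC)O[C@@H]1C[C@@H](C#C/C=C/C)[C@H](CO[Si](CC)(CC)CC)C(=O)[C@]1(C)O[Si](CC)(CC)CC | intermediate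
18 | (2R,3R,5R,6R)-6-methyl-3-{[(2R,3R)-3-methyloxiran-2-yl]ethynyl}-5,6-bis(triethylsilyloxy)-2-[(triethylsilyloxy)methyl]cyclohexan-1-one | CC[Si](CC)(CC)O[C@@H]1C[C@@H](C#C[C@H]2O[C@@H]2C)[C@H](CO[Si](CC)(CC)CC)C(=O)[C@]1(C)O[Si](CC)(CC)CC | intermediate
19 | lithium enolate of 18 (C1–O–Li, C1=C2; other centres as in 18) (formed in the flask) | CC[Si](CC)(CC)O[C@@H]1C[C@@H](C#C[C@H]2O[C@@H]2C)C(CO[Si](CC)(CC)CC)=C(O[Li])[C@]1(C)O[Si](CC)(CC)CC | intermediate
20 | (2R,3S,5R,6R)-6-methyl-3-{[(2R,3R)-3-methyloxiran-2-yl]ethynyl}-2-(phenylselanyl)-5,6-bis(triethylsilyloxy)-2-[(triethylsilyloxy)methyl]cyclohexan-1-one, selenium trans to the alkynyl group (formed in the flask) | CC[Si](CC)(CC)O[C@@H]1C[C@@H](C#C[C@H]2O[C@@H]2C)[C@](CO[Si](CC)(CC)CC)([Se]c2ccccc2)C(=O)[C@]1(C)O[Si](CC)(CC)CC | intermediate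
21 | selenoxide of 20, configuration at selenium not defined (formed in the flask) | CC[Si](CC)(CC)O[C@@H]1C[C@@H](C#C[C@H]2O[C@@H]2C)[C@](CO[Si](CC)(CC)CC)([Se](=O)c2ccccc2)C(=O)[C@]1(C)O[Si](CC)(CC)CC | intermediate
22 | (5R,6R)-6-methyl-3-{[(2R,3R)-3-methyloxiran-2-yl]ethynyl}-5,6-bis(triethylsilyloxy)-2-[(triethylsilyloxy)methyl]cyclohex-2-en-1-one | CC[Si](CC)(CC)O[C@@H]1CC(C#C[C@H]2O[C@@H]2C)=C(CO[Si](CC)(CC)CC)C(=O)[C@]1(C)O[Si](CC)(CC)CC | intermediate
23 | (5R,6R)-5,6-dihydroxy-2-(hydroxymethyl)-6-methyl-3-{[(2R,3R)-3-methyloxiran-2-yl]ethynyl}cyclohex-2-en-1-one | O[C@@H]1CC(C#C[C@H]2O[C@@H]2C)=C(CO)C(=O)[C@]1(C)O | intermediate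
24 | (6R,7R)-6,7-dihydroxy-7-methyl-3-[(2S,3R)-3-methyloxiran-2-yl]-5,6,7,8-tetrahydro-1H-isochromen-8-one | O[C@@H]1CC2=C(COC([C@H]3O[C@@H]3C)=C2)C(=O)[C@]1(C)O | intermediate
25 | orsellinic acid, 2,4-dihydroxy-6-methylbenzoic acid | Cc1cc(O)cc(O)c1C(=O)O | starting material
26 | tert-butyldimethylsilyl 2,4-bis(tert-butyldimethylsilyloxy)-6-methylbenzoate (formed in the flask) | Cc1cc(O[Si](C)(C)C(C)(C)C)cc(O[Si](C)(C)C(C)(C)C)c1C(=O)O[Si](C)(C)C(C)(C)C | intermediate
27 | 2,4-bis(tert-butyldimethylsilyloxy)-6-methylbenzoic acid | Cc1cc(O[Si](C)(C)C(C)(C)C)cc(O[Si](C)(C)C(C)(C)C)c1C(=O)O | intermediate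
28 | 2,4-bis(tert-butyldimethylsilyloxy)-6-methylbenzoyl chloride (formed in the flask) | Cc1cc(O[Si](C)(C)C(C)(C)C)cc(O[Si](C)(C)C(C)(C)C)c1C(Cl)=O | intermediate
29 | (6R,7R)-7-hydroxy-7-methyl-3-[(2S,3R)-3-methyloxiran-2-yl]-8-oxo-5,6,7,8-tetrahydro-1H-isochromen-6-yl 2,4-bis(tert-butyldimethylsilyloxy)-6-methylbenzoate | Cc1cc(O[Si](C)(C)C(C)(C)C)cc(O[Si](C)(C)C(C)(C)C)c1C(=O)O[C@@H]1CC2=C(COC([C@H]3O[C@@H]3C)=C2)C(=O)[C@]1(C)O | intermediate
30 | (6R,7R)-7-hydroxy-7-methyl-3-[(2S,3R)-3-methyloxiran-2-yl]-8-oxo-5,6,7,8-tetrahydro-1H-isochromen-6-yl 2,4-dihydroxy-6-methylbenzoate | Cc1cc(O)cc(O)c1C(=O)O[C@@H]1CC2=C(COC([C@H]3O[C@@H]3C)=C2)C(=O)[C@]1(C)O | target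

## Step count and least certain steps

Total: 15 steps. Longest linear sequence: 13 steps (steps 1–5, 7–12, 14 and 15, from lactone 1).

Step 12 (proposed new method). The amine may add without turning over, the oxygen may still attack C4 and lead on to a furan, or the amine may open the oxirane; the 1,6-mode of this catalysis is not established for a tethered alcohol. Fallback, from 23 back to 24, by known chemistry: stoichiometric diethylamine in ethanol at room temperature should add to C3 and give the dienaminone (5R,6R)-3-{2-(diethylamino)-2-[(2R,3R)-3-methyloxiran-2-yl]ethenyl}-5,6-dihydroxy-2-(hydroxymethyl)-6-methylcyclohex-2-en-1-one F1. Brief treatment with pyridinium p-toluenesulfonate in CH2Cl2 should let the C1 hydroxyl replace the amine at C3 by addition–elimination, returning to the route at 24. This is the amine-adduct/acid-closure sequence used to force 6-endo closure of hydroxy ynones.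

Step 7 (key step). The chelating α-silyloxy ketone may slow the nickel cycle so that 1,2-addition or simple recovery of 8 competes, and capture by formaldehyde may be incomplete or repeated. Fallback, from 8 and lithium enynide 13 (made from 11 as in the route) back to 16: transmetalation with ZnBr2 gives bromo[(3E)-pent-3-en-1-yn-1-yl]zinc F2. With t-BuMe2SiOTf in Et2O–THF at −40 °C this should add in conjugate fashion to 8 (silyl-triflate-promoted conjugate alkynylation) to give the silyl enol ether tert-butyl{[(3R,5R,6R)-6-methyl-3-[(3E)-pent-3-en-1-yn-1-yl]-5,6-bis(triethylsilyloxy)cyclohex-1-en-1-yl]oxy}dimethylsilane F3. Hydroxymethylation of F3 with aqueous formaldehyde 12 and Yb(OTf)3 in THF returns to the route at 16. The same two bonds are formed in two separate operations.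

Step 10. Facial selectivity of the selenenylation may be poor or reversed, which leaves no hydrogen syn to selenium at C3, and the β-silyloxy group may be lost from the enolate. Fallback, from 18 back to 22: the lithium enolate 19 is brominated with N-bromosuccinimide at −78 °C to (2S,3S,5R,6R)-2-bromo-6-methyl-3-{[(2R,3R)-3-methyloxiran-2-yl]ethynyl}-5,6-bis(triethylsilyloxy)-2-[(triethylsilyloxy)methyl]cyclohexan-1-one F4. If the electrophile enters syn to the alkynyl group, the halogen is anti-periplanar to H-3, and DBU in toluene should give 22 by E2 elimination. This fallback is complementary in its stereochemical requirement to the syn-elimination.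

Step 3. The amide oxygen may displace the primary triflate (iminolactone formation and return to 2), or a silyl group may migrate to the primary oxygen. Fallback, from 3 back to 5, without an sp3 leaving group:
- Dess–Martin oxidation of 3 gives (2R,3S)-N-methoxy-N,2-dimethyl-4-oxo-2,3-bis(triethylsilyloxy)butanamide F5.
- Wittig reaction with Ph3P=CHOMe gives (2R,3R)-N,5-dimethoxy-N,2-dimethyl-2,3-bis(triethylsilyloxy)pent-4-enamide F6 as an E/Z mixture.
- Hg(OAc)2 in aqueous THF followed by KI hydrolyses the enol ether to (2R,3R)-N-methoxy-N,2-dimethyl-5-oxo-2,3-bis(triethylsilyloxy)pentanamide F7.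
- Wittig methylenation with Ph3P=CH2 returns to the route at 5.

Step 14. Acylation by the di-ortho-substituted acyl chloride may be too slow, so that 24 decomposes or the acyl chloride is lost. Fallback, from 25 and 24 back to 30, changing the acyl donor and the order of phenol unmasking:
- 25 with acetone, (CF3CO)2O and CF3CO2H gives 7-hydroxy-2,2,5-trimethyl-4H-1,3-benzodioxin-4-one F8.
- t-BuMe2SiCl and imidazole give 7-(tert-butyldimethylsilyloxy)-2,2,5-trimethyl-4H-1,3-benzodioxin-4-one F9.
- The sodium alkoxide of 24 (NaN(SiMe3)2, THF, −78 °C) opens F9 at the acyl carbon with loss of acetone to give (6R,7R)-7-hydroxy-7-methyl-3-[(2S,3R)-3-methyloxiran-2-yl]-8-oxo-5,6,7,8-tetrahydro-1H-isochromen-6-yl 4-(tert-butyldimethylsilyloxy)-2-hydroxy-6-methylbenzoate F10.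
- Bu4NF with AcOH removes the remaining silyl ether and returns to the route at 30.

## Further compounds

F1 | step 12 | (5R,6R)-3-{2-(diethylamino)-2-[(2R,3R)-3-methyloxiran-2-yl]ethenyl}-5,6-dihydroxy-2-(hydroxymethyl)-6-methylcyclohex-2-en-1-one | O[C@@H]1CC(C=C(N(CC)CC)[C@H]2O[C@@H]2C)=C(CO)C(=O)[C@]1(C)O
F2 | step 7 | bromo[(3E)-pent-3-en-1-yn-1-yl]zinc | C/C=C/C#C[Zn]Br
F3 | step 7 | tert-butyl{[(3R,5R,6R)-6-methyl-3-[(3E)-pent-3-en-1-yn-1-yl]-5,6-bis(triethylsilyloxy)cyclohex-1-en-1-yl]oxy}dimethylsilane | CC[Si](CC)(CC)O[C@@H]1C[C@@H](C#C/C=C/C)C=C(O[Si](C)(C)C(C)(C)C)[C@]1(C)O[Si](CC)(CC)CC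
F4 | step 10 | (2S,3S,5R,6R)-2-bromo-6-methyl-3-{[(2R,3R)-3-methyloxiran-2-yl]ethynyl}-5,6-bis(triethylsilyloxy)-2-[(triethylsilyloxy)methyl]cyclohexan-1-one | CC[Si](CC)(CC)O[C@@H]1C[C@@H](C#C[C@H]2O[C@@H]2C)[C@](Br)(CO[Si](CC)(CC)CC)C(=O)[C@]1(C)O[Si](CC)(CC)CC
F5 | step 3 | (2R,3S)-N-methoxy-N,2-dimethyl-4-oxo-2,3-bis(triethylsilyloxy)butanamide | CC[Si](CC)(CC)O[C@H](C=O)[C@@](C)(O[Si](CC)(CC)CC)C(=O)N(C)OC
F6 | step 3 | (2R,3R)-N,5-dimethoxy-N,2-dimethyl-2,3-bis(triethylsilyloxy)pent-4-enamide (E/Z mixture) | CC[Si](CC)(CC)O[C@H](C=COC)[C@@](C)(O[Si](CC)(CC)CC)C(=O)N(C)OC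
F7 | step 3 | (2R,3R)-N-methoxy-N,2-dimethyl-5-oxo-2,3-bis(triethylsilyloxy)pentanamide | CC[Si](CC)(CC)O[C@H](CC=O)[C@@](C)(O[Si](CC)(CC)CC)C(=O)N(C)OC
F8 | step 14 | 7-hydroxy-2,2,5-trimethyl-4H-1,3-benzodioxin-4-one | Cc1cc(O)cc2OC(C)(C)OC(=O)c12
F9 | step 14 | 7-(tert-butyldimethylsilyloxy)-2,2,5-trimethyl-4H-1,3-benzodioxin-4-one | Cc1cc(O[Si](C)(C)C(C)(C)C)cc2OC(C)(C)OC(=O)c12
F10 | step 14 | (6R,7R)-7-hydroxy-7-methyl-3-[(2S,3R)-3-methyloxiran-2-yl]-8-oxo-5,6,7,8-tetrahydro-1H-isochromen-6-yl 4-(tert-butyldimethylsilyloxy)-2-hydroxy-6-methylbenzoate | Cc1cc(O[Si](C)(C)C(C)(C)C)cc(O)c1C(=O)O[C@@H]1CC2=C(COC([C@H]3O[C@@H]3C)=C2)C(=O)[C@]1(C)O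
A1 | alternative 1 | (6R,7R)-7-methyl-3-[(2S,3R)-3-methyloxiran-2-yl]-6,7-bis(triethylsilyloxy)-5,6,7,8-tetrahydro-1H-isochromen-8-one | CC[Si](CC)(CC)O[C@@H]1CC2=C(COC([C@H]3O[C@@H]3C)=C2)C(=O)[C@]1(C)O[Si](CC)(CC)CC
A2 | alternative 1 | (2Z,5R,6R)-3-iodo-6-methyl-1-[(2S,3R)-3-methyloxiran-2-yl]-5,6-bis(triethylsilyloxy)nona-2,8-diene-1,7-dione | C=CC(=O)[C@](C)(O[Si](CC)(CC)CC)[C@H](O[Si](CC)(CC)CC)C/C(I)=C/C(=O)[C@H]1O[C@@H]1C
A3 | alternative 2 | (5R,6R)-5-(tert-butyldimethylsilyloxy)-6-hydroxy-2-{[(4-methoxyphenyl)methoxy]methyl}-6-methyl-3-{[(2R,3R)-3-methyloxiran-2-yl]ethynyl}cyclohex-2-en-1-one | CC(C)(C)[Si](C)(C)O[C@@H]1CC(C#C[C@H]2O[C@@H]2C)=C(COCc2ccc(OC)cc2)C(=O)[C@]1(C)O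
A4 | alternative 2 | 1-[(1S,5R)-5-(tert-butyldimethylsilyloxy)-1-hydroxy-2-{[(4-methoxyphenyl)methoxy]methyl}-3-{[(2R,3R)-3-methyloxiran-2-yl]ethynyl}cyclopent-2-en-1-yl]ethan-1-one | CC(=O)[C@]1(O)C(COCc2ccc(OC)cc2)=C(C#C[C@H]2O[C@@H]2C)C[C@H]1O[Si](C)(C)C(C)(C)C
A5 | alternative 3 | (6R,7R)-6-hydroxy-7-methyl-3-[(2S,3R)-3-methyloxiran-2-yl]-7-(triethylsilyloxy)-5,6,7,8-tetrahydro-1H-isochromen-8-one | O[C@@H]1CC2=C(COC([C@H]3O[C@@H]3C)=C2)C(=O)[C@]1(C)O[Si](CC)(CC)CC
A6 | alternative 3 | (2R)-2-methyl-3-{4-methyl-6-[(2S,3R)-3-methyloxiran-2-yl]-2H-pyran-3-yl}-3-oxo-2-(triethylsilyloxy)propanal | O=C[C@@](C)(O[Si](CC)(CC)CC)C(=O)C1=C(C)C=C([C@H]2O[C@@H]2C)OC1
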